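The data were generated by integration from invented constants, and the scatter is random.

At 2.50 h in Tuesday's run, homo dimer outweighs target by a ratio of 20.5, and I want to know what that ratio becomes in each flask.

| flask | starting material | second substrate | free catalyst | remark | time |
|---|---|---|---|---|---|
| Tuesday's | 20 mM | 20 mM | 1 mM | run made earlier |  |
| Saturday's | 10 mM | 20 mM | 1 mM | run made earlier |  |
| Thursday's | 15 mM | 20 mM | 1 mM | run made earlier |  |
| Friday's | 20 mM | 20 mM | 2 mM | run made earlier |  |
| east | 20 mM | 20.0 mM (fed, over 2.0 h) | 1.0 mM | all else is in the flask from the start; the feed brings no volume worth counting | 30 h |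
| north-east | 20 mM | 20.0 mM | 1.0 mM | everything together at the start | 30 h |
| west | 20 mM | 20.0 mM (fed, over 20 h) | 1.0 mM | all else is in the flask from the start; the feed brings no volume worth counting | 30 h |
| north-west | 20 mM (fed, over 20 h) | 20.0 mM | 1.0 mM | all else is in the flask from the start; the feed brings no volume worth counting | 30 h |

| run | time / h | homo dimer / % | target / % |
|---|---|---|---|
| Tuesday's | 2.50 | 75.8 | 3.7 |
| Tuesday's | 4.00 | 81.9 | 7.4 |
| Tuesday's | 6.00 | 82.4 | 12.6 |
| Tuesday's | 8.00 | 83.3 | 13.2 |
| Tuesday's | 12.0 | 82.8 | 15.8 |
| Tuesday's | 20.0 | 82.9 | 16.0 |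
| Tuesday's | 30.0 | 83.5 | 14.2 |
| Saturday's | 5.00 | 72.7 | 15.8 |
| Saturday's | 10.0 | 71.8 | 26.4 |
| Saturday's | 15.0 | 74.2 | 27.9 |
| Saturday's | 20.0 | 73.2 | 27.7 |
| Saturday's | 25.0 | 71.5 | 27.7 |
| Saturday's | 30.0 | 72.1 | 27.1 |
| Saturday's | 40.0 | 74.2 | 26.4 |
| Thursday's | 2.00 | 67.9 | 4.4 |
| Thursday's | 6.00 | 79.7 | 14.2 |
| Thursday's | 10.0 | 79.6 | 20.2 |
| Thursday's | 15.0 | 79.0 | 19.3 |
| Thursday's | 20.0 | 77.5 | 20.5 |
| Thursday's | 30.0 | 79.6 | 20.3 |
| Thursday's | 40.0 | 80.1 | 18.9 |
| Friday's | 8.00 | 72.7 | 28.7 |
| Friday's | 15.0 | 72.3 | 30.0 |
| Friday's | 20.0 | 71.6 | 28.1 |
| Friday's | 30.0 | 70.8 | 28.3 |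
| Friday's | 40.0 | 71.4 | 27.8 |

(each reading ± 1 percentage point)

- in percentages every species weighs as the starting material in it: one homo dimer counts as two
- a reading or a percentage of target counts all its forms, free or not

- which flask leads in amount of homo dimer, in percent of the starting material charged ("all alike" within 1.5 percentage points) (east / north-east / west / north-west / all alike)
- how much homo dimer is there at the end, in percent of the starting material charged: east
- how much homo dimer is there at the end, in percent of the starting material charged: north-east
- how much homo dimer is there at the end, in percent of the starting material charged: west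
- how much homo dimer is there at the end, in percent of the starting material charged: north-west

How fast does each route consume starting material? By balance, 20.5% of it is left at that time in Tuesday's run, and a second-order loss to homo dimer then reads as a lifetime of 0.645 h at 20 mM. Later the remainder falls from 10.7% at 4.00 h to 5.00% at 6.00 h, which reads as a pseudo-first-order lifetime under the catalyst of 2.63 h, scatter included. So I get the crossing level 4.90 mM, the c(starting material) at which homo dimer and 1 mM of catalyst consume it equally fast.

What should a batch give if the catalyst worked from the start? Integrating both rates from 4.08 times the crossing level gives target at 39.8%. Tuesday's run reads 16.0% at 20.0 h, less than that, so I suspect the second substrate of holding the catalyst early.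

What then do the flasks give? I reckon north-east repeats Tuesday's run, 83.5%. For west, fed over 20 h, I assume the catalyst works from the start, so I take 60.2%, and east, fed over 2.0 h, I put midway at 71.8%. North-west is fed 1.00 mM/h; leaving aside the early hours, when second substrate may hold the catalyst, that balances both losses at 1.90 mM, below the crossing level, so I give homo dimer 27.9%. So I put north-east in the lead.

The forecast differs: it puts west in the lead with 91%, beside east 84%, north-east 83% and north-west 64%, on the ground that “substrate is scarce while A burns off to dimer”, A being the starting material.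

Homo dimer ends at 74.6% in east, 83.6% in north-east, 60.8% in west and 26.4% in north-west, so north-east leads.

    starting material + free catalyst ⇌ catalyst intermediate A (K = 150 /M, k = 490 /M/h)
    catalyst intermediate A → free catalyst + target (k = 73.0 /h)
    second substrate + free catalyst ⇌ catalyst intermediate B (K = 10000 /M, k = 3700 /M/h)
    catalyst intermediate B → free catalyst + second product (k = 5.70 /h)
    2 starting material → homo dimer (k = 42.0 /M/h)
    crystals ⇌ target, rate k6*(cs6 - [target]) while solid is left; crystals form when [target] > cs6 (solubility = 15.0 mM, k = 3.20 /h)

In north-west at 20.0 h, starting material stands at 1.66 mM, below the crossing level of 4.90 mM. The neighbouring flask is like north-west but holds 12 mM of starting material, fed over the same 20 h, which is 0.600 mM/h. The same balance puts its level at 1.26 mM and the share of homo dimer at 20.5%. That flask ends with 18.9% homo dimer and 81.0% target.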